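**Two runs.** Wednesday's flask held 13.9 times the reagent of Saturday's flask. Yet at the last reading it holds 5.76 times the target, a smaller factor.

| flask | substrate | reagent | catalyst | remark | time |
|---|---|---|---|---|---|
| Saturday's | 10 mM | 5.4 mM | 0.29 mM | run made earlier |  |
| Wednesday's | 10 mM | 75 mM | 0.29 mM | run made earlier |  |
| oak | 10 mM | 25.0 mM | 0.29 mM |  | 3.0 min |
| maple | 10 mM | 12.0 mM | 0.29 mM |  | 3.0 min |
| birch | 10 mM | 50.0 mM | 0.29 mM |  | 3.0 min |
| elm | 10 mM | 4.00 mM | 0.29 mM |  | 3.0 min |

- Saturday's (time / s: target / %): 12.0: 0.6; 25.0: 1.2; 40.0: 1.2; 50.0: 3.7; 60.0: 4.6; 80.0: 7.9; 90.0: 9.1
- Wednesday's (time / s: target / %): 10.0: 2.1; 15.0: 7.6; 25.0: 15.7; 40.0: 26.3; 50.0: 32.7; 80.0: 50.4; 90.0: 52.4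

(readings scatter by 1 percentage point)



* all flasks from highest to lowest amount of target, in percent of the substrate charged, at 3.0 min (oak / maple / birch / elm)
* the amount of target, in percent of the substrate charged of the flask you put first, at 3.0 min
* the amount of target, in percent of the substrate charged of the flask you put last, at 3.0 min

**Bench rule.** You would scale target with reagent. For birch against elm, that says 12.5 times. The two runs show that the rule breaks somewhere between their charges.

**The fork.** Both runs start slowly and then speed up, so a middle form lies between substrate and target. Follow one molecule there. Reagent carries it on, and other ways take it elsewhere. Its chance of going on is reagent/(reagent + h), where h, at this catalyst charge, is the reagent level at which both outcomes are equally likely. The two last readings give h = 43.9 mM, the even-odds reagent. This is a reading, and each point carries a scatter of 1 percentage point. Elm stands at 0.0911 of h, where the chance still grows nearly in step with reagent, and birch stands at 1.14 of h, where it does not.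

**The reckoning.** Wednesday's readings from 40.0 s to 90.0 s give a first-order constant of 0.00874 s⁻¹. Carried to 3.0 min, that puts Wednesday's curve at 78.3%. Now assume every flask shares that time shape and scale by the chance. Birch comes to 66.1% and elm to 10.4%. The order follows the reagent charge, with birch first.

**The result.** The forecast, higher than this reckoning, gives birch > oak > maple > elm, with 72% for birch and 14% for elm, on the ground that “The rate constant is therefore less than proportional to reagent”. The flasks give birch > oak > maple > elm, with birch at 68.9% and elm at 12.5%.

    substrate + catalyst ⇌ catalyst + intermediate (K = 0.490, k = 54.0 L mol⁻¹ s⁻¹)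
    reagent + catalyst + intermediate → catalyst + target (k = 3400 L² mol⁻² s⁻¹)
    intermediate → side product (k = 0.00570 s⁻¹)

**What h means.** The middle form is the intermediate, and falling back to substrate is one of its other ways. In birch, that falling back and the time allowed are parts of what holds the target at 68.9%, and they act together: removing the falling back gives 80.9%, and a tenfold time gives 88.7%. The chances put birch at 6.38 times elm, and birch stands at 5.51 times elm's target. The chances put oak at 1.69 times maple, and oak stands at 1.62 times maple's target.

The data are calculated from invented constants; noise was put on by code.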